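**Strategy.** The route rests on taking C19, the oxidised one-carbon branch on quaternary C4, back into the ring (labdane numbering). Ring A (C1–C5, C10) is therefore derived from a seven-membered ring C10–C1–C2–C3–C4–C19–C5 in which C19 is a ketone carbon flanked by C4 and ring-fusion C5. Photochemical Wolff rearrangement of the C4 diazoketone shifts C5 from C19 to C4 with retention, contracts the ring to ring A and releases C19 as the ester that becomes the C4 hydroxymethyl group. The precursor is a trans-fused bicyclo[5.4.0]undecanone that already carries the C10 methyl, the 8(17)-methylidene and a C9 vinyl handle for the side chain.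

Key step: step 6

Remark: labdane numbering is used for all compounds (in the seven-membered-ring compounds the ring ketone carbon is already called C19), and compounds 1, 2, 6 and 18 are assumed to be purchasable.

Step 1
Reactants: 1 3-methylcyclohept-2-en-1-one; 2 propyne
Product: 5 trimethyl{[(3S)-3-methyl-3-[(E)-prop-1-enyl]cyclohept-1-en-1-yl]oxy}silane, via propenylalane 3 (not isolated), via aluminium enolate 4 (not isolated)
Conditions: i-Bu2AlH, hexane, 55 °C; then 1, Cu(O2CC4H3S) (10 mol %), chiral phosphinamine ligand (11 mol %), Et2O, −30 °C; then Me3SiOTf, −78 °C to rt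
Reagents that add atoms: trimethylsilyl trifluoromethanesulfonate, C[Si](C)(C)OS(=O)(=O)C(F)(F)F
Why: Syn-hydroalumination of propyne gives the (E)-alkenylalane, whose copper-catalysed asymmetric conjugate addition to the β-methyl enone sets the C10 quaternary centre under ligand control (ligand enantiomer chosen for the (S)-product), and O-silylation of the aluminium enolate fixes the C5–C19 enolate regiochemistry.

Step 2
Reactants: 6 but-3-yn-1-ol
Product: 7 but-3-yn-1-yl trifluoromethanesulfonate
Conditions: Tf2O, pyridine, CH2Cl2, −78 to 0 °C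
Reagents that add atoms: trifluoromethanesulfonic anhydride, O=S(=O)(OS(=O)(=O)C(F)(F)F)C(F)(F)F
Why: O-Triflation of the primary alcohol (sulfonate ester formation) gives a very reactive SN2 electrophile, and no stereocentre is involved.

Step 3
Reactants: 5 trimethyl{[(3S)-3-methyl-3-[(E)-prop-1-enyl]cyclohept-1-en-1-yl]oxy}silane; 7 but-3-yn-1-yl trifluoromethanesulfonate
Product: 9 (2S,3S)-2-(but-3-ynyl)-3-methyl-3-[(E)-prop-1-enyl]cycloheptan-1-one, via lithium enolate 8 (not isolated)
Conditions: MeLi, THF, 0 °C; then 7, −78 to −30 °C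
Reagents that add atoms: none
Why: MeLi cleaves the silyl enol ether to the regiodefined lithium enolate, which is C-alkylated by the primary triflate (enolate alkylation, SN2) anti to the pseudo-axial propenyl group on C10, so the butynyl chain at the new, still epimerisable C5 centre should end trans to propenyl (2S), any cis epimer being removed by chromatography.

Step 4
Reactants: 9 (2S,3S)-2-(but-3-ynyl)-3-methyl-3-[(E)-prop-1-enyl]cycloheptan-1-one
Product: 10 (1R,4aS,9aS)-1-ethenyl-9a-methyl-2-methylidene-decahydro-5H-benzo[7]annulen-5-one (trans-fused)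
Conditions: Pd(OAc)2 (5 mol %), PPh3 (10 mol %), benzene, 65 °C
Reagents that add atoms: none
Why: Palladium-catalysed Alder-ene cycloisomerisation of the 1,7-enyne (hydropalladation of the alkyne, 6-exo carbopalladation of the propenyl alkene, β-hydride elimination toward its methyl) closes ring B through a chair-like transition state with the two seven-ring bonds equatorial and the C10 methyl axial, which should place the new C9 vinyl group equatorial and cis to that methyl and deliver the 8(17)-methylidene directly.

Step 5
Reactants: 10 (1R,4aS,9aS)-1-ethenyl-9a-methyl-2-methylidene-decahydro-5H-benzo[7]annulen-5-one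
Product: 12 (1R,4aS,9aS)-6-diazo-1-ethenyl-9a-methyl-2-methylidene-decahydro-5H-benzo[7]annulen-5-one, via trifluoroacetyl ketone 11 (not isolated)
Conditions: LiN(SiMe3)2, THF, −78 °C; CF3CO2CH2CF3; then MeSO2N3, Et3N, H2O, MeCN, rt
Reagents that add atoms: methanesulfonyl azide, CS(=O)(=O)N=[N+]=[N-]
Why: Kinetic deprotonation at the unhindered C4 methylene, Claisen-type trifluoroacetylation and detrifluoroacetylative (Regitz-type) diazo transfer install the diazo group regioselectively at C4 without touching C5 or any stereocentre.

Step 6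
Reactants: 12 (1R,4aS,9aS)-6-diazo-1-ethenyl-9a-methyl-2-methylidene-decahydro-5H-benzo[7]annulen-5-one
Product: 14 methyl 13,14,15,16,18-pentanor-ent-labda-8(17),11-dien-19-oate (both C4 epimers), via ketene 13 (not isolated)
Conditions: hν (Hg lamp, Pyrex, λ > 300 nm), MeOH, 20 °C
Reagents that add atoms: methanol, CO
Why: Irradiation expels N2 from the cyclic, s-cis-locked α-diazoketone while C5 shifts from the carbonyl carbon C19 to the diazo carbon C4 (Wolff rearrangement), and the resulting ketene 13 is trapped by methanol as the ester. The closest known reaction type is the photochemical Wolff ring contraction of 2-diazocycloalkanones to the next lower cycloalkanecarboxylates. Ring A (C10–C1–C2–C3–C4–C5) is closed by this 1,2-shift, that is by contraction of the seven-membered ring with extrusion of C19, not by cyclisation of a chain. The migrating C5 keeps its configuration, so the trans ring fusion from step 4 is carried over unchanged, and the only new centre, C4–H, arises from unselective ketene protonation and is erased in step 7. The step needs rearrangement to win over carbene addition to the two alkenes and over C–H insertion, which the concerted pathway of the s-cis diazoketone under direct irradiation without metal catalysts should secure; regiochemistry is not in question because C5 is the only migrating candidate on C19.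

Step 7
Reactants: 14 methyl 13,14,15,16,18-pentanor-ent-labda-8(17),11-dien-19-oate
Product: 16 methyl 13,14,15,16-tetranor-ent-labda-8(17),11-dien-19-oate, via lithium ester enolate 15 (not isolated)
Conditions: LiN(i-Pr)2, THF, −78 °C; MeI, DMPU, −78 to 0 °C
Reagents that add atoms: iodomethane, CI
Why: Ester enolate alkylation in which MeI approaches the exocyclic C4 enolate from the equatorial face, away from the axial C10 methyl (1,3-diaxial shielding), so the new methyl should be equatorial and the ester axial and cis to C20, which is the C19 (4R) configuration.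

Step 8
Reactants: 16 methyl 13,14,15,16-tetranor-ent-labda-8(17),11-dien-19-oate
Product: 17 13,14,15,16-tetranor-ent-labda-8(17),11-dien-19-ol
Conditions: LiAlH4, THF, reflux
Reagents that add atoms: none
Why: LiAlH4 reduction of the hindered axial ester to the neopentyl primary alcohol, in which isolated alkenes are inert and no stereocentre changes.

Step 9
Reactants: 18 tert-butyl 4-chloro-3-oxobutanoate
Product: 19 tert-butyl 4-acetoxy-3-oxobutanoate
Conditions: KOAc, DMF, rt to 40 °C
Reagents that add atoms: potassium acetate, CC(=O)[O-].[K+]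
Why: SN2 displacement of the activated α-chloro ketone chloride by acetate, with no stereocentre involved.

Step 10
Reactants: 19 tert-butyl 4-acetoxy-3-oxobutanoate
Product: 20 tert-butyl (E)-4-acetoxy-3-{[(trifluoromethyl)sulfonyl]oxy}but-2-enoate
Conditions: Tf2O, Me4NOH (aq), toluene, 0 °C, 10 min
Reagents that add atoms: trifluoromethanesulfonic anhydride, O=S(=O)(OS(=O)(=O)C(F)(F)F)C(F)(F)F
Why: O-Sulfonylation of the non-chelated tetramethylammonium enolate of the β-keto ester should give the (E)-enol triflate (triflate trans to the ester, acetoxymethyl cis), the alkene geometry that becomes 13Z after coupling, while brief biphasic contact at 0 °C should spare the acetate.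

Step 11
Reactants: 17 13,14,15,16-tetranor-ent-labda-8(17),11-dien-19-ol; 20 tert-butyl (E)-4-acetoxy-3-{[(trifluoromethyl)sulfonyl]oxy}but-2-enoate
Product: 22 tert-butyl (13Z)-16-acetoxy-19-hydroxy-ent-labda-8(17),13-dien-15-oate, via bis-boryl intermediate 21 (not isolated)
Conditions: 9-BBN-H (2.2 equiv), THF, 0 °C to rt; then 20, PdCl2(dppf) (5 mol %), K3PO4 (3 M aq), DMF, rt
Reagents that add atoms: none
Why: 9-BBN should hydroborate the unhindered monosubstituted C11=C12 vinyl group anti-Markovnikov in preference to the flanked 8(17)-methylidene, and B-alkyl Suzuki–Miyaura coupling with the enol triflate forms C12–C13 with retention of alkene geometry (13Z), no stereocentre being formed.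

Step 12
Reactants: 22 tert-butyl (13Z)-16-acetoxy-19-hydroxy-ent-labda-8(17),13-dien-15-oate
Product: 24 (13Z)-16-acetoxy-19-hydroxy-ent-labda-8(17),13-dien-15-oic acid, via bis-silyl intermediate 23 (not isolated)
Conditions: Me3SiOTf, 2,6-lutidine, CH2Cl2, 0 °C; then H2O (pH 5 buffer)
Reagents that add atoms: none
Why: Me3SiOTf/2,6-lutidine converts the tert-butyl ester into the silyl ester with loss of 2-methylpropene (silyl-transfer ester cleavage) under buffered aprotic conditions that should leave the allylic acetate, the 13Z alkene and the methylidene untouched, and aqueous work-up hydrolyses the silyl ester and the transient C19 silyl ether.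

**Compound list**

1 | 3-methylcyclohept-2-en-1-one | CC1=CC(=O)CCCC1 | starting material
2 | propyne | CC#C | starting material
3 | (E)-prop-1-enyl(diisobutyl)aluminium | C/C=C/[Al](CC(C)C)CC(C)C | intermediate (not isolated)
4 | diisobutylaluminium enolate of 3-methyl-3-[(E)-prop-1-enyl]cycloheptanone (C5=C19 enolate) | C1=C(O[Al](CC(C)C)CC(C)C)CCCC[C@@]1(C)/C=C/C | intermediate (not isolated)
5 | trimethyl{[(3S)-3-methyl-3-[(E)-prop-1-enyl]cyclohept-1-en-1-yl]oxy}silane | C1=C(O[Si](C)(C)C)CCCC[C@@]1(C)/C=C/C | intermediate
6 | but-3-yn-1-ol | C#CCCO | starting material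
7 | but-3-yn-1-yl trifluoromethanesulfonate | C#CCCOS(=O)(=O)C(F)(F)F | intermediate
8 | lithium enolate of 3-methyl-3-[(E)-prop-1-enyl]cycloheptanone (C5=C19 enolate) | C1=C(O[Li])CCCC[C@@]1(C)/C=C/C | intermediate (not isolated)
9 | (2S,3S)-2-(but-3-ynyl)-3-methyl-3-[(E)-prop-1-enyl]cycloheptan-1-one (butynyl trans to propenyl) | C#CCC[C@@H]1C(=O)CCCC[C@@]1(C)/C=C/C | intermediate
10 | (1R,4aS,9aS)-1-ethenyl-9a-methyl-2-methylidene-decahydro-5H-benzo[7]annulen-5-one (trans-fused; C5–H anti to the C10 methyl; vinyl cis to that methyl) | C=C1CC[C@@H]2C(=O)CCCC[C@@]2(C)[C@@H]1C=C | intermediate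
11 | 6-(trifluoroacetyl) derivative of ketone 10 (trifluoroacetyl on C4) | C=C1CC[C@@H]2C(=O)C(C(=O)C(F)(F)F)CCC[C@@]2(C)[C@@H]1C=C | intermediate (not isolated)
12 | (1R,4aS,9aS)-6-diazo-1-ethenyl-9a-methyl-2-methylidene-decahydro-5H-benzo[7]annulen-5-one (diazo on C4) | C=C1CC[C@@H]2C(=O)C(=[N+]=[N-])CCC[C@@]2(C)[C@@H]1C=C | intermediate
13 | ring-contracted ketene (C4=C19=O) of the 13,14,15,16,18-pentanor-ent-labda-8(17),11-diene skeleton | C=C1CC[C@@H]2C(=C=O)CCC[C@@]2(C)[C@@H]1C=C | intermediate (not isolated)
14 | methyl 13,14,15,16,18-pentanor-ent-labda-8(17),11-dien-19-oate (both C4 epimers) | C=C1CC[C@@H]2C(C(=O)OC)CCC[C@@]2(C)[C@@H]1C=C | intermediate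
15 | lithium enolate of ester 14 | C=C1CC[C@@H]2C(=C(O[Li])OC)CCC[C@@]2(C)[C@@H]1C=C | intermediate (not isolated)
16 | methyl 13,14,15,16-tetranor-ent-labda-8(17),11-dien-19-oate (ester axial, cis to C20) | C=C1CC[C@@H]2[C@](C)(C(=O)OC)CCC[C@@]2(C)[C@@H]1C=C | intermediate
17 | 13,14,15,16-tetranor-ent-labda-8(17),11-dien-19-ol | C=C1CC[C@@H]2[C@](C)(CO)CCC[C@@]2(C)[C@@H]1C=C | intermediate
18 | tert-butyl 4-chloro-3-oxobutanoate | CC(C)(C)OC(=O)CC(=O)CCl | starting material
19 | tert-butyl 4-acetoxy-3-oxobutanoate | CC(=O)OCC(=O)CC(=O)OC(C)(C)C | intermediate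
20 | tert-butyl (E)-4-acetoxy-3-{[(trifluoromethyl)sulfonyl]oxy}but-2-enoate | CC(C)(C)OC(=O)/C=C(\COC(C)=O)OS(=O)(=O)C(F)(F)F | intermediate
21 | C12-(9-borabicyclo[3.3.1]nonan-9-yl) O19-(9-borabicyclo[3.3.1]nonan-9-yl) derivative of 13,14,15,16-tetranor-ent-labd-8(17)-en-19-ol | C=C1CC[C@@H]2[C@](C)(COB3C4CCCC3CCC4)CCC[C@@]2(C)[C@@H]1CCB1C2CCCC1CCC2 | intermediate (not isolated)
22 | tert-butyl (13Z)-16-acetoxy-19-hydroxy-ent-labda-8(17),13-dien-15-oate | C=C1CC[C@@H]2[C@](C)(CO)CCC[C@@]2(C)[C@@H]1CC/C(=C/C(=O)OC(C)(C)C)COC(C)=O | intermediate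
23 | trimethylsilyl (13Z)-16-acetoxy-19-(trimethylsilyloxy)-ent-labda-8(17),13-dien-15-oate | C=C1CC[C@@H]2[C@](C)(CO[Si](C)(C)C)CCC[C@@]2(C)[C@@H]1CC/C(=C/C(=O)O[Si](C)(C)C)COC(C)=O | intermediate (not isolated)
24 | (13Z)-16-acetoxy-19-hydroxy-ent-labda-8(17),13-dien-15-oic acid (CNP0136049.1; 4R,5S,9R,10S) | C=C1CC[C@@H]2[C@](C)(CO)CCC[C@@]2(C)[C@@H]1CC/C(=C/C(=O)O)COC(C)=O | target

**Totals**

Total step count: 12. Longest linear sequence: 9 steps (steps 1, 3, 4, 5, 6, 7, 8, 11, 12).

**Steps most likely to fail**

1. Step 3. O-alkylation of the hindered enolate, E2 elimination of the homopropargylic triflate and incomplete facial selectivity at C5 may all erode the yield of the trans-disposed ketone. The fallback sets out from 5 and returns at 9. A Mukaiyama–Michael addition of 5 to acrolein (BF3·OEt2, CH2Cl2, −78 °C) should give 3-[(1S,2S)-2-methyl-7-oxo-2-((E)-prop-1-enyl)cycloheptyl]propanal F1. Ohira–Bestmann homologation of the aldehyde (dimethyl (1-diazo-2-oxopropyl)phosphonate, K2CO3, MeOH) then gives the terminal alkyne 9. The basic medium of the second operation would also equilibrate C5, so the epimers can be separated and the unwanted one recycled.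

2. Step 4. β-Hydride elimination toward C9 instead of the methyl (conjugated diene), slow six-ring closure or a non-chair transition state that erodes control at C9 may spoil the cycloisomerisation. The fallback sets out from 9 and returns at 10. Markovnikov hydrobromination of the terminal alkyne (B-bromo-9-borabicyclo[3.3.1]nonane, then AcOH) should give (2S,3S)-2-(3-bromobut-3-enyl)-3-methyl-3-[(E)-prop-1-enyl]cycloheptan-1-one F2. An intramolecular Heck reaction (Pd(OAc)2, PPh3, Et3N, MeCN, 80 °C) closes ring B by oxidative addition of the vinyl bromide to zerovalent palladium, 6-exo carbopalladation and β-hydride elimination, giving 10.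

3. Step 11. Hydroboration of the 8(17)-methylidene, hydrolysis of the acetate by the aqueous base, or ionisation of the allylic acetate by zerovalent palladium may compete with the coupling. The fallback sets out from 17, uses 20 and returns at 22. Selective hydroboration–oxidation with disiamylborane (then NaBO3) should give 13,14,15,16-tetranor-ent-labd-8(17)-ene-12,19-diol F3. Appel iodination of the unhindered primary hydroxyl (I2, PPh3, imidazole) gives 12-iodo-13,14,15,16-tetranor-ent-labd-8(17)-en-19-ol F4. Zinc insertion (Zn, LiCl, THF), with the hindered neopentyl hydroxyl expected to be tolerated, gives [19-hydroxy-13,14,15,16-tetranor-ent-labd-8(17)-en-12-yl]zinc iodide F5. Negishi coupling of F5 with 20 (Pd(OAc)2, SPhos, THF, rt, no aqueous base) returns 22.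

**Further compounds**

F1 | step 3 | 3-[(1S,2S)-2-methyl-7-oxo-2-((E)-prop-1-enyl)cycloheptyl]propanal | O=CCC[C@@H]1C(=O)CCCC[C@@]1(C)/C=C/C
F2 | step 4 | (2S,3S)-2-(3-bromobut-3-enyl)-3-methyl-3-[(E)-prop-1-enyl]cycloheptan-1-one | C=C(Br)CC[C@@H]1C(=O)CCCC[C@@]1(C)/C=C/C
F3 | step 11 | 13,14,15,16-tetranor-ent-labd-8(17)-ene-12,19-diol | C=C1CC[C@@H]2[C@](C)(CO)CCC[C@@]2(C)[C@@H]1CCO
F4 | step 11 | 12-iodo-13,14,15,16-tetranor-ent-labd-8(17)-en-19-ol | C=C1CC[C@@H]2[C@](C)(CO)CCC[C@@]2(C)[C@@H]1CCI
F5 | step 11 | [19-hydroxy-13,14,15,16-tetranor-ent-labd-8(17)-en-12-yl]zinc iodide | C=C1CC[C@@H]2[C@](C)(CO)CCC[C@@]2(C)[C@@H]1CC[Zn]I
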